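**Plan**

1. Retrosynthesis (chain numbered C1 at the oxolanone to C11 at the carbinol): after desilylation, the C5–C6 sp2–sp3 bond is cut (B-alkyl Suzuki) into a dienyl furanone and an iodo-alkylidene oxolanone. The exocyclic C=C of the oxolanone is then cut (Horner–Wadsworth–Emmons), and the O1–C5 bond of the furanone is cut back to a cyclopropene acid made from a terminal alkyne and ethyl diazoacetate.
2. Forward: ynone → (R)-propargylic silyl ether → cyclopropene acid → furanone ring (step 7) → aldehyde → enal → diene. Separately, pentynol → (E)-iodo aldehyde, and the chiral-pool oxolanone → phosphonate → (Z)-alkylidene oxolanone. The halves are joined by hydroboration/Suzuki coupling, then the silyl group is removed.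
3. Stereochemistry: C11 (R) from Noyori transfer hydrogenation of the ynone; oxolanone C5 (S) from (5S)-5-(hydroxymethyl)oxolan-2-one; C8=C9 (E) from a stabilised Wittig reagent; C4=C5 (E) from syn-carboalumination; exocyclic (Z) from a kinetic Horner–Wadsworth–Emmons reaction.
4. Enabling feature: in the furanone the unsubstituted methylene C5 lies between O1 and the C3=C4 enoate, cis to the carboxyl carbon C2. C3–C4–C5 is therefore a ring-opened cyclopropene (C4 and C5 from a terminal alkyne, C3 and C2 from the diazoacetate), and release of the three-ring strain drives O1–C5 bond formation. The step is run before any chain olefin exists.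

Key step: step 7

Remark: 7, 8 and 21 are carried as mixtures of epimers at a carbon that becomes sp2 in a later step, so their SMILES leave that centre open.

**Route**

Step 1
Reactants: 1 methyl 3,3-dimethoxypropanoate
Product: 3 5,5-dimethoxy-1-(trimethylsilyl)pent-1-yn-3-one, via Weinreb amide 2 (not isolated)
Conditions: MeNH(OMe)·HCl, i-PrMgCl, THF, −20 °C; then LiC≡CSiMe3 (from ethynyltrimethylsilane, n-BuLi), −20 → 0 °C; aq. NH4Cl
Reagents that add atoms: ethynyltrimethylsilane, C#C[Si](C)(C)C
Why: One-pot Weinreb ketone synthesis, in which the chloromagnesium amide turns the ester into the N-methoxy-N-methylamide and the chelated tetrahedral adduct of the lithium acetylide prevents over-addition and releases the ynone on work-up.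

Step 2
Reactants: 3 5,5-dimethoxy-1-(trimethylsilyl)pent-1-yn-3-one
Product: 4 (3R)-5,5-dimethoxy-1-(trimethylsilyl)pent-1-yn-3-ol
Conditions: Ru[(R,R)-TsDPEN](p-cymene) (preformed amido complex, 1 mol%), i-PrOH, rt
Reagents that add atoms: none
Why: Noyori asymmetric transfer hydrogenation of an alkynyl ketone, in which the (R,R)-ligand differentiates the alkynyl from the alkyl substituent in the six-membered hydride-transfer transition state and should set the (R)-carbinol, the later C11 stereocentre.

Step 3
Reactants: 4 (3R)-5,5-dimethoxy-1-(trimethylsilyl)pent-1-yn-3-ol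
Product: 5 tert-butyl{[(3R)-5,5-dimethoxy-1-(trimethylsilyl)pent-1-yn-3-yl]oxy}dimethylsilane
Conditions: TBSCl, imidazole, DMF, rt
Reagents that add atoms: tert-butyldimethylsilyl chloride, CC(C)(C)[Si](C)(C)Cl
Why: Standard silylation of a secondary alcohol, which masks the hydroxyl against O–H insertion of the rhodium carbenoid in step 5.

Step 4
Reactants: 5 tert-butyl{[(3R)-5,5-dimethoxy-1-(trimethylsilyl)pent-1-yn-3-yl]oxy}dimethylsilane
Product: 6 tert-butyl{[(3R)-5,5-dimethoxypent-1-yn-3-yl]oxy}dimethylsilane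
Conditions: K2CO3, MeOH, rt
Reagents that add atoms: none
Why: Base-catalysed methanolysis of the alkynyl C–Si bond frees the terminal alkyne and leaves the silyl ether and the acetal untouched.

Step 5
Reactants: 6 tert-butyl{[(3R)-5,5-dimethoxypent-1-yn-3-yl]oxy}dimethylsilane
Product: 7 ethyl 2-{(1R)-1-[(tert-butyldimethylsilyl)oxy]-3,3-dimethoxypropyl}cycloprop-2-ene-1-carboxylate (epimers at C1)
Conditions: ethyl diazoacetate (syringe pump), Rh2(OAc)4 (1 mol%), CH2Cl2, rt
Reagents that add atoms: ethyl diazoacetate, CCOC(=O)C=[N+]=[N-]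
Why: Rh2(OAc)4-catalysed [2+1] cyclopropenation of a terminal alkyne by the ester carbenoid, on a substrate that holds no competing olefin; the new sp3 centre is formed without control because it is erased in step 7.

Step 6
Reactants: 7 ethyl 2-{(1R)-1-[(tert-butyldimethylsilyl)oxy]-3,3-dimethoxypropyl}cycloprop-2-ene-1-carboxylate
Product: 8 2-{(1R)-1-[(tert-butyldimethylsilyl)oxy]-3,3-dimethoxypropyl}cycloprop-2-ene-1-carboxylic acid (epimers at C1)
Conditions: LiOH, THF/MeOH/H2O, 0 °C → rt; then 1 M HCl to pH 4, 0 °C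
Reagents that add atoms: lithium hydroxide, [Li+].[OH-]
Why: Saponification of the ethyl ester, which 2-alkylcycloprop-2-ene-1-carboxylates tolerate, followed by mild acidification that spares the acetal and the silyl ether.

Step 7
Reactants: 8 2-{(1R)-1-[(tert-butyldimethylsilyl)oxy]-3,3-dimethoxypropyl}cycloprop-2-ene-1-carboxylic acid
Product: 9 4-{(1R)-1-[(tert-butyldimethylsilyl)oxy]-3,3-dimethoxypropyl}furan-2(5H)-one
Conditions: Ph3PAuNTf2 (2 mol%), CH2Cl2, 0 °C → rt
Reagents that add atoms: none
Why: The cationic gold complex binds the cyclopropene at its unsubstituted olefinic carbon, the resulting tertiary cyclopropyl cation opens with cleavage of the bond between that carbon and the carboxyl-bearing sp3 carbon, and the vinyl gold carbenoid so formed is attacked at the carbenoid carbon by the cis carboxyl oxygen, after which protodeauration by the acid proton leaves the O1–C5 bond and the C5 methylene (a formal intramolecular O–H insertion driven by release of the three-ring strain). The closest known reaction type is the thermal or late-metal-catalysed ring-opening cycloisomerisation of cycloprop-2-ene-1-carboxylic acids and esters to furan-2(5H)-ones. The five-membered lactone closes by 5-exo-trig attack of oxygen on the gold–carbon double bond. No stereocentre is created: the two epimers at the cyclopropene sp3 carbon converge because that carbon becomes the sp2 C3 of the furanone, and the silyloxy-bearing centre next to the ring is not touched. The step needs ring opening towards the unsubstituted olefinic carbon (the other mode would give a 5-substituted furanone), which the preference of the electrophilic metal for the less substituted carbon and the more stabilised cation secures, and it needs the carboxyl group cis to the carbenoid carbon, which the allyl-cation character of the intermediate allows from either epimer. Chemoselectivity is secured by the substrate, which holds no olefin that the rhodium carbenoid of step 5 or the gold carbenoid could cyclopropanate.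

Step 8
Reactants: 9 4-{(1R)-1-[(tert-butyldimethylsilyl)oxy]-3,3-dimethoxypropyl}furan-2(5H)-one
Product: 10 (3R)-3-[(tert-butyldimethylsilyl)oxy]-3-(5-oxo-2,5-dihydrofuran-3-yl)propanal
Conditions: TFA, CH2Cl2/H2O, 0 °C
Reagents that add atoms: water, O
Why: Acid-catalysed hydrolysis of the dimethyl acetal through the oxocarbenium ion, under brief cold conditions that the secondary silyl ether and the furanone should survive.

Step 9
Reactants: 10 (3R)-3-[(tert-butyldimethylsilyl)oxy]-3-(5-oxo-2,5-dihydrofuran-3-yl)propanal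
Product: 11 (2E,5R)-5-[(tert-butyldimethylsilyl)oxy]-2-methyl-5-(5-oxo-2,5-dihydrofuran-3-yl)pent-2-enal
Conditions: Ph3P=C(CH3)CHO, toluene, 60 °C
Reagents that add atoms: 2-(triphenylphosphoranylidene)propanal, CC(C=O)=P(c1ccccc1)(c1ccccc1)c1ccccc1
Why: Wittig reaction with a stabilised α-methyl ylide, which reacts once with the unhindered aldehyde under thermodynamic control and should give the (E)-2-methyl enal, setting the C8=C9 geometry.

Step 10
Reactants: 11 (2E,5R)-5-[(tert-butyldimethylsilyl)oxy]-2-methyl-5-(5-oxo-2,5-dihydrofuran-3-yl)pent-2-enal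
Product: 12 4-{(1R,3E)-1-[(tert-butyldimethylsilyl)oxy]-4-methylhexa-3,5-dien-1-yl}furan-2(5H)-one
Conditions: Zn, CH2Br2, TiCl4 (preformed reagent), THF/CH2Cl2, 0 °C → rt
Reagents that add atoms: dibromomethane, BrCBr
Why: Non-basic Takai–Lombardo methylenation converts the enal carbonyl into the terminal vinyl group without attacking the lactone carbonyl or deprotonating the furanone, and the trisubstituted olefin keeps its geometry.

Step 11
Reactants: 13 pent-4-yn-1-ol
Product: 15 (4E)-5-iodo-4-methylpent-4-en-1-ol, via vinylalane 14 (not isolated)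
Conditions: Me3Al, Cp2ZrCl2, CH2Cl2, 0 °C → rt; then I2, THF, −30 → 0 °C; aq. K2CO3
Reagents that add atoms: trimethylaluminium, C[Al](C)C; iodine, II
Why: Negishi zirconium-catalysed syn-carboalumination puts methyl on the internal and aluminium on the terminal alkyne carbon, and iododealumination with retention should give the (E)-vinyl iodide that later defines the C4=C5 geometry.

Step 12
Reactants: 15 (4E)-5-iodo-4-methylpent-4-en-1-ol
Product: 16 (4E)-5-iodo-4-methylpent-4-enal
Conditions: Dess–Martin periodinane, CH2Cl2, rt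
Reagents that add atoms: none
Why: Dess–Martin oxidation of a primary alcohol to the aldehyde under neutral conditions that leave the vinyl iodide intact.

Step 13
Reactants: 17 (5S)-5-(hydroxymethyl)oxolan-2-one
Product: 18 (2S)-5-oxooxolane-2-carbaldehyde
Conditions: Dess–Martin periodinane, CH2Cl2, 0 °C → rt
Reagents that add atoms: none
Why: Dess–Martin oxidation under neutral conditions should give the α-oxygenated aldehyde without epimerising the chiral-pool stereocentre.

Step 14
Reactants: 18 (2S)-5-oxooxolane-2-carbaldehyde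
Product: 19 (5S)-5-(2-methylprop-1-en-1-yl)oxolan-2-one
Conditions: i-PrPPh3I, n-BuLi, THF, 0 °C; then 18, −78 °C → rt
Reagents that add atoms: isopropyltriphenylphosphonium iodide, CC(C)[P+](c1ccccc1)(c1ccccc1)c1ccccc1.[I-]
Why: Wittig olefination with the non-stabilised isopropylidene ylide at low temperature, where addition to the aldehyde should outrun attack on the lactone carbonyl and enolisation, so the (S) centre is carried over unchanged.

Step 15
Reactants: 19 (5S)-5-(2-methylprop-1-en-1-yl)oxolan-2-one
Product: 21 diethyl [(5S)-5-(2-methylprop-1-en-1-yl)-2-oxooxolan-3-yl]phosphonate (epimers at C3), via enol phosphate 20 (not isolated)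
Conditions: LiN(i-Pr)2 (1.1 equiv), THF, −78 °C; ClP(O)(OEt)2; then LiN(i-Pr)2 (2.2 equiv), −78 °C → rt; AcOH
Reagents that add atoms: diethyl chlorophosphate, CCOP(=O)(Cl)OCC
Why: O-phosphorylation of the lactone enolate followed by base-induced 1,3-migration of phosphorus from oxygen to carbon (vinyl phosphate to phosphonate rearrangement) gives the α-phosphono lactone, epimeric at a carbon that becomes sp2 in step 16.

Step 16
Reactants: 21 diethyl [(5S)-5-(2-methylprop-1-en-1-yl)-2-oxooxolan-3-yl]phosphonate; 16 (4E)-5-iodo-4-methylpent-4-enal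
Product: 22 (3Z,5S)-3-[(4E)-5-iodo-4-methylpent-4-en-1-ylidene]-5-(2-methylprop-1-en-1-yl)oxolan-2-one
Conditions: 21, KN(SiMe3)2, 18-crown-6, THF, −78 °C; then 16, −78 °C
Reagents that add atoms: none
Why: Horner–Wadsworth–Emmons olefination of an α-phosphono lactone under dissociating conditions (potassium ion sequestered by 18-crown-6, −78 °C), where addition is irreversible and the kinetically formed (Z)-alkylidene lactone (chain cis to the carbonyl) should predominate, the (E) isomer being removed at this small-fragment stage.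

Step 17
Reactants: 12 4-{(1R,3E)-1-[(tert-butyldimethylsilyl)oxy]-4-methylhexa-3,5-dien-1-yl}furan-2(5H)-one; 22 (3Z,5S)-3-[(4E)-5-iodo-4-methylpent-4-en-1-ylidene]-5-(2-methylprop-1-en-1-yl)oxolan-2-one
Product: 24 (3Z,5S)-3-[(4E,8E,11R)-11-[(tert-butyldimethylsilyl)oxy]-4,8-dimethyl-11-(5-oxo-2,5-dihydrofuran-3-yl)undeca-4,8-dien-1-ylidene]-5-(2-methylprop-1-en-1-yl)oxolan-2-one, via alkylborane 23 (not isolated)
Conditions: 12, 9-BBN, THF, 0 °C → rt; then 22, Pd(dppf)Cl2 (5 mol%), AsPh3, aq. K3PO4, DMF, rt
Reagents that add atoms: none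
Why: B-alkyl Suzuki–Miyaura coupling, in which 9-BBN should add anti-Markovnikov to the terminal vinyl group of the diene only (the trisubstituted olefin, the ring olefin and the lactone carbonyl being far less reactive) and the primary alkylborane couples with the (E)-vinyl iodide with retention of geometry to form the C5–C6 bond.

Step 18
Reactants: 24 (3Z,5S)-3-[(4E,8E,11R)-11-[(tert-butyldimethylsilyl)oxy]-4,8-dimethyl-11-(5-oxo-2,5-dihydrofuran-3-yl)undeca-4,8-dien-1-ylidene]-5-(2-methylprop-1-en-1-yl)oxolan-2-one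
Product: 25 (3Z,5S)-3-[(4E,8E,11R)-11-hydroxy-4,8-dimethyl-11-(5-oxo-2,5-dihydrofuran-3-yl)undeca-4,8-dien-1-ylidene]-5-(2-methylprop-1-en-1-yl)oxolan-2-one
Conditions: HF·pyridine, pyridine, THF, 0 °C → rt
Reagents that add atoms: none
Why: Fluoride-mediated cleavage of the secondary silyl ether under buffered, non-basic conditions that should spare both lactones and the (Z)-alkylidene geometry.

**Compound list**

1 | methyl 3,3-dimethoxypropanoate | COC(OC)CC(=O)OC | starting material
2 | N-methoxy-N-methyl-3,3-dimethoxypropanamide (not isolated) | CON(C)C(=O)CC(OC)OC | intermediate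
3 | 5,5-dimethoxy-1-(trimethylsilyl)pent-1-yn-3-one | COC(OC)CC(=O)C#C[Si](C)(C)C | intermediate
4 | (3R)-5,5-dimethoxy-1-(trimethylsilyl)pent-1-yn-3-ol | COC(OC)C[C@@H](O)C#C[Si](C)(C)C | intermediate
5 | tert-butyl{[(3R)-5,5-dimethoxy-1-(trimethylsilyl)pent-1-yn-3-yl]oxy}dimethylsilane | COC(OC)C[C@@H](O[Si](C)(C)C(C)(C)C)C#C[Si](C)(C)C | intermediate
6 | tert-butyl{[(3R)-5,5-dimethoxypent-1-yn-3-yl]oxy}dimethylsilane | COC(OC)C[C@@H](O[Si](C)(C)C(C)(C)C)C#C | intermediate
7 | ethyl 2-{(1R)-1-[(tert-butyldimethylsilyl)oxy]-3,3-dimethoxypropyl}cycloprop-2-ene-1-carboxylate (epimers at C1) | COC(OC)C[C@@H](O[Si](C)(C)C(C)(C)C)C1=CC1C(=O)OCC | intermediate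
8 | 2-{(1R)-1-[(tert-butyldimethylsilyl)oxy]-3,3-dimethoxypropyl}cycloprop-2-ene-1-carboxylic acid (epimers at C1) | COC(OC)C[C@@H](O[Si](C)(C)C(C)(C)C)C1=CC1C(=O)O | intermediate
9 | 4-{(1R)-1-[(tert-butyldimethylsilyl)oxy]-3,3-dimethoxypropyl}furan-2(5H)-one | COC(OC)C[C@@H](O[Si](C)(C)C(C)(C)C)C1=CC(=O)OC1 | intermediate
10 | (3R)-3-[(tert-butyldimethylsilyl)oxy]-3-(5-oxo-2,5-dihydrofuran-3-yl)propanal | O=CC[C@@H](O[Si](C)(C)C(C)(C)C)C1=CC(=O)OC1 | intermediate
11 | (2E,5R)-5-[(tert-butyldimethylsilyl)oxy]-2-methyl-5-(5-oxo-2,5-dihydrofuran-3-yl)pent-2-enal | O=C/C(C)=C/C[C@@H](O[Si](C)(C)C(C)(C)C)C1=CC(=O)OC1 | intermediate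
12 | 4-{(1R,3E)-1-[(tert-butyldimethylsilyl)oxy]-4-methylhexa-3,5-dien-1-yl}furan-2(5H)-one | C=C/C(C)=C/C[C@@H](O[Si](C)(C)C(C)(C)C)C1=CC(=O)OC1 | intermediate
13 | pent-4-yn-1-ol | C#CCCCO | starting material
14 | [(1E)-5-(dimethylalumanyloxy)-2-methylpent-1-en-1-yl]dimethylalumane (not isolated) | C[Al](C)/C=C(\C)CCCO[Al](C)C | intermediate
15 | (4E)-5-iodo-4-methylpent-4-en-1-ol | OCCC/C(C)=C/I | intermediate
16 | (4E)-5-iodo-4-methylpent-4-enal | O=CCC/C(C)=C/I | intermediate
17 | (5S)-5-(hydroxymethyl)oxolan-2-one | OC[C@@H]1CCC(=O)O1 | starting material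
18 | (2S)-5-oxooxolane-2-carbaldehyde | O=C[C@@H]1CCC(=O)O1 | intermediate
19 | (5S)-5-(2-methylprop-1-en-1-yl)oxolan-2-one | CC(C)=C[C@@H]1CCC(=O)O1 | intermediate
20 | diethyl (5S)-5-(2-methylprop-1-en-1-yl)-4,5-dihydrofuran-2-yl phosphate (not isolated) | CC(C)=C[C@@H]1CC=C(OP(=O)(OCC)OCC)O1 | intermediate
21 | diethyl [(5S)-5-(2-methylprop-1-en-1-yl)-2-oxooxolan-3-yl]phosphonate (epimers at C3) | CC(C)=C[C@@H]1CC(P(=O)(OCC)OCC)C(=O)O1 | intermediate
22 | (3Z,5S)-3-[(4E)-5-iodo-4-methylpent-4-en-1-ylidene]-5-(2-methylprop-1-en-1-yl)oxolan-2-one | CC(C)=C[C@@H]1C/C(=C/CC/C(C)=C/I)C(=O)O1 | intermediate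
23 | 4-{(1R,3E)-6-(9-borabicyclo[3.3.1]nonan-9-yl)-1-[(tert-butyldimethylsilyl)oxy]-4-methylhex-3-en-1-yl}furan-2(5H)-one (not isolated) | B1(C2CCCC1CCC2)CC/C(C)=C/C[C@@H](O[Si](C)(C)C(C)(C)C)C1=CC(=O)OC1 | intermediate
24 | (3Z,5S)-3-[(4E,8E,11R)-11-[(tert-butyldimethylsilyl)oxy]-4,8-dimethyl-11-(5-oxo-2,5-dihydrofuran-3-yl)undeca-4,8-dien-1-ylidene]-5-(2-methylprop-1-en-1-yl)oxolan-2-one | CC(C)=C[C@@H]1C/C(=C/CC/C(C)=C/CC/C(C)=C/C[C@@H](O[Si](C)(C)C(C)(C)C)C2=CC(=O)OC2)C(=O)O1 | intermediate
25 | (3Z,5S)-3-[(4E,8E,11R)-11-hydroxy-4,8-dimethyl-11-(5-oxo-2,5-dihydrofuran-3-yl)undeca-4,8-dien-1-ylidene]-5-(2-methylprop-1-en-1-yl)oxolan-2-one | CC(C)=C[C@@H]1C/C(=C/CC/C(C)=C/CC/C(C)=C/C[C@@H](O)C2=CC(=O)OC2)C(=O)O1 | target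

**Step count**

Total step count: 18. Longest linear sequence: 12 steps (steps 1–10, 17 and 18).

**Steps most likely to fail**

Step 7. The ring may open towards the substituted olefinic carbon, the gold carbenoid may be captured by an acetal oxygen, or the strained acid may oligomerise before it cyclises. The fallback sets out from 6 and comes back at 9, and closes the furanone by olefination instead of carbenoid insertion. Gold-catalysed oxidation of the terminal alkyne of 6 with 8-methylquinoline N-oxide in the presence of (diethoxyphosphoryl)acetic acid (Ph3PAuNTf2, 1,2-dichloroethane, rt) should give the α-acyloxy ketone F1. An intramolecular Horner–Wadsworth–Emmons reaction under mild Masamune–Roush conditions (LiCl, i-Pr2NEt, MeCN, 0 °C) should then form C3=C4 and give 9; the mild base is chosen to limit epimerisation next to the ketone.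

Step 16. The adducts may equilibrate towards the more stable (E)-alkylidene lactone, so the geometric selectivity may be poor. The fallback sets out from 19 and comes back at 22, and moves the olefination to an open chain, where Still–Gennari control is best established, with the lactone closed afterwards. Lactone 19 is saponified, silylated and freed from the silyl ester (KOH, MeOH/H2O; TBSCl, imidazole, DMF; K2CO3, MeOH/H2O) to give the silyloxy acid F2, which is esterified (MeI, K2CO3, DMF) to the methyl ester F3. Phosphorylation of its lithium enolate with bis(2,2,2-trifluoroethyl) phosphorochloridate and base-induced oxygen-to-carbon migration (LiN(i-Pr)2, THF, −78 °C) should give the bis(trifluoroethyl) phosphonate F4. Olefination of 16 (KN(SiMe3)2, 18-crown-6, THF, −78 °C) should give the (2Z)-enoate F5. HF·pyridine then removes the silyl group, and the freed hydroxyl closes onto the cis ester to give 22.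

Step 17. The hydroboration may lose chemoselectivity (attack at the internal olefin or reduction of a lactone carbonyl), and the furanone may degrade under the basic aqueous coupling. The fallback sets out from 10 and comes back at 24; it grows the chain linearly on the furanone by two Nozaki–Hiyama–Kishi/Claisen cycles and attaches the oxolanone last. Aldehyde 10 and 2-bromopropene (CrCl2, NiCl2 cat., DMF) should give the allylic alcohol F6. Vinyl ether exchange (ethyl vinyl ether, Hg(OAc)2 cat.) gives the allyl vinyl ether F7, whose Claisen rearrangement (toluene, 130 °C) through a chair transition state should give the (4E)-aldehyde F8. The same operations give the allylic alcohol F9, the allyl vinyl ether F10 and the (4E,8E)-aldehyde F11. A Horner–Wadsworth–Emmons reaction of F11 with 21 (KN(SiMe3)2, 18-crown-6, THF, −78 °C) then gives 24.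

**Further compounds**

F1 | step 7 | (3R)-3-[(tert-butyldimethylsilyl)oxy]-5,5-dimethoxy-2-oxopentyl (diethoxyphosphoryl)acetate | COC(OC)C[C@@H](O[Si](C)(C)C(C)(C)C)C(=O)COC(=O)CP(=O)(OCC)OCC
F2 | step 16 | (4S)-4-[(tert-butyldimethylsilyl)oxy]-6-methylhept-5-enoic acid | CC(C)=C[C@@H](O[Si](C)(C)C(C)(C)C)CCC(=O)O
F3 | step 16 | methyl (4S)-4-[(tert-butyldimethylsilyl)oxy]-6-methylhept-5-enoate | CC(C)=C[C@@H](O[Si](C)(C)C(C)(C)C)CCC(=O)OC
F4 | step 16 | methyl (4S)-2-[bis(2,2,2-trifluoroethoxy)phosphoryl]-4-[(tert-butyldimethylsilyl)oxy]-6-methylhept-5-enoate | CC(C)=C[C@@H](O[Si](C)(C)C(C)(C)C)CC(C(=O)OC)P(=O)(OCC(F)(F)F)OCC(F)(F)F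
F5 | step 16 | methyl (2Z,6E)-2-{(2S)-2-[(tert-butyldimethylsilyl)oxy]-4-methylpent-3-en-1-yl}-7-iodo-6-methylhepta-2,6-dienoate | CC(C)=C[C@@H](O[Si](C)(C)C(C)(C)C)C/C(=C/CC/C(C)=C/I)C(=O)OC
F6 | step 17 | 4-{(1R)-1-[(tert-butyldimethylsilyl)oxy]-3-hydroxy-4-methylpent-4-en-1-yl}furan-2(5H)-one | C=C(C)C(O)C[C@@H](O[Si](C)(C)C(C)(C)C)C1=CC(=O)OC1
F7 | step 17 | 4-{(1R)-1-[(tert-butyldimethylsilyl)oxy]-3-(ethenyloxy)-4-methylpent-4-en-1-yl}furan-2(5H)-one | C=COC(C[C@@H](O[Si](C)(C)C(C)(C)C)C1=CC(=O)OC1)C(C)=C
F8 | step 17 | (4E,7R)-7-[(tert-butyldimethylsilyl)oxy]-4-methyl-7-(5-oxo-2,5-dihydrofuran-3-yl)hept-4-enal | O=CCC/C(C)=C/C[C@@H](O[Si](C)(C)C(C)(C)C)C1=CC(=O)OC1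
F9 | step 17 | 4-{(1R,3E)-1-[(tert-butyldimethylsilyl)oxy]-7-hydroxy-4,8-dimethylnona-3,8-dien-1-yl}furan-2(5H)-one | C=C(C)C(O)CC/C(C)=C/C[C@@H](O[Si](C)(C)C(C)(C)C)C1=CC(=O)OC1
F10 | step 17 | 4-{(1R,3E)-1-[(tert-butyldimethylsilyl)oxy]-7-(ethenyloxy)-4,8-dimethylnona-3,8-dien-1-yl}furan-2(5H)-one | C=COC(CC/C(C)=C/C[C@@H](O[Si](C)(C)C(C)(C)C)C1=CC(=O)OC1)C(C)=C
F11 | step 17 | (4E,8E,11R)-11-[(tert-butyldimethylsilyl)oxy]-4,8-dimethyl-11-(5-oxo-2,5-dihydrofuran-3-yl)undeca-4,8-dienal | O=CCC/C(C)=C/CC/C(C)=C/C[C@@H](O[Si](C)(C)C(C)(C)C)C1=CC(=O)OC1
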